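Readings and results stem from a simulated flask from invented constants; scatter was added.

At 12 h, the time at which Saturday's flask is to be read, we compare every flask by one number: [target] as a share of the substrate charged. Saturday's flask holds less substrate than partner, 1.20 M against 3.00 M, so substrate is its limiting reagent, and both of its charges are Wednesday's multiplied by 3.00.

| setting | Wednesday's | Thursday's | Monday's | Saturday's |
|---|---|---|---|---|
| substrate | 0.400 M | 0.400 M | 0.800 M | 1.20 M |
| partner | 1.00 M | 2.00 M | 1.00 M | 3.00 M |
| time |  |  |  | 12 h |

| run | time / h | [target] / M |
|---|---|---|
| Wednesday's run | 0.68 | 0.0081 |
| Wednesday's run | 2.1 | 0.0354 |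
| Wednesday's run | 4.0 | 0.0795 |
| Wednesday's run | 6.3 | 0.1210 |
| Wednesday's run | 9.0 | 0.1464 |
| Wednesday's run | 12 | 0.1565 |
| Thursday's run | 0.68 | 0.0119 |
| Thursday's run | 2.1 | 0.0608 |
| Thursday's run | 4.0 | 0.1281 |
| Thursday's run | 6.3 | 0.1807 |
| Thursday's run | 9.0 | 0.2168 |
| Thursday's run | 12 | 0.2226 |
| Monday's run | 0.68 | 0.0109 |
| Monday's run | 2.1 | 0.0647 |
| Monday's run | 4.0 | 0.1515 |
| Monday's run | 6.3 | 0.2241 |
| Monday's run | 9.0 | 0.2702 |
| Monday's run | 12 | 0.2900 |

(each reading ± 0.002 M)

- how the opening rate goes with [partner] round the charge of the Wednesday's run: the exponent of the rate at two percent of substrate gone to target
- how the opening rate goes with [substrate] round the charge of the Wednesday's run: the exponent of the rate at two percent of substrate gone to target (one fixed amount of target, the same in the runs compared)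
- target in the Saturday's run at 12 h, as a share of the substrate charged

- Overall: substrate + partner -> target.
- Constant volume, constant temperature.
- "The second partner" is partner.
- An order is taken over about fifteen percent of the charge, up and down.

Our zero of the scale is the symmetric case, in which multiplying both charges by one factor leaves the share as it was. The last readings give these shares:

Wednesday 39.1%, Thursday 55.6%, Monday 36.2%

Doubling partner and doubling substrate then give two exponents of the share:

partner 0.508, substrate −0.110

Their sum is the scale exponent, the power of the common factor by which the share departs from the symmetric case:

0.398

Saturday's share = 39.1% × 3.00^0.398 = 60.6%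

The first objection is that Monday's flask still gains 0.0198 M between 9.0 h and 12 h, so these shares are not end points; but we compare them at one clock time, which is also the time asked. The second is scatter, which puts about 0.0403 on the exponent, and the exponent is larger than that, so the departure stands. The third we cannot compute away: the exponents were measured over a factor of 2.00 and are used over 3.00, and we have no run to test that.

For the opening orders, the first readings give 0.555 for partner and 0.428 for substrate, but the scatter is 24.7% of Wednesday's first reading. The second readings give 0.780 and 0.870, but they lie past the 0.00800 M of target at which the orders are asked. We place each order between its two values.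

The forecast gave 0.55 for partner, 0.6 for substrate and 61% for Saturday's flask, the last of these resting in part on “Empirical scaling of the plateaus”.

The simulation gives 60.5% for Saturday's flask, with orders of 0.56 for partner and 0.62 for substrate.

    substrate → intermediate (0.2855 /h)
    intermediate + partner → target (0.2318 /M/h)
    intermediate → side product (0.1156 /h)
    partner → lost reagent (0.05652 /h)
    target → decomposed product (0.02239 /h)

Removing the path from partner to lost reagent moves the readings by 13 in units of the scatter, root mean square. Saturday's share stands 21 percentage points above Wednesday's, where the symmetric case puts it level, and the scale exponent, 0.398 from the two doublings, reads 0.397 from Saturday's flask against Wednesday's.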